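(All runs stem from a simulated flask from invented constants.)

Divide the logarithm of what a flask keeps of its left-handed substrate by the partner it wasted, and the clock drops out.

common to all: left-handed substrate 0.25 M; right-handed substrate 0.25 M
- south: partner 0.30 M (fed, over 20 s); catalyst 0.80 mM; run made earlier
- north: partner 0.30 M (fed, over 20 s); catalyst 1.8 mM; run made earlier
- west: partner 0.60 M (fed, over 20 s); catalyst 1.2 mM; run made earlier
- flask: partner 0.300 M (fed, over 20 s); catalyst 1.2 mM; time 10 min

- south (time / min: left-handed substrate / %, left-handed product / %, right-handed substrate / %): 1.33: 21.1, 30.2, 49.1; 4.00: 20.0, 30.7, 46.9; 6.00: 19.0, 29.6, 49.0; 10.0: 19.4, 30.0, 47.5
- north (time / min: left-handed substrate / %, left-handed product / %, right-handed substrate / %): 2.50: 12.1, 38.8, 46.6; 5.00: 12.3, 38.8, 47.6; 8.00: 12.7, 36.5, 44.8; 10.0: 12.0, 38.2, 46.7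
- west (time / min: left-handed substrate / %, left-handed product / %, right-handed substrate / %): 2.50: 3.6, 48.9, 43.7; 5.00: 1.6, 46.8, 44.0; 8.00: 1.6, 48.5, 42.4; 10.0: 2.8, 47.8, 42.1

(standard deviation of a reading: 1 percentage point)

- catalyst is single-handed; left-handed substrate and right-handed substrate are mirror images of each other, charged as a racemate, each of them at the stated concentration
- the numbers in the tables scatter by 1 percentage point (one standard deviation)
- steps thought possible: partner -> decomposed reagent; partner + catalyst + left-handed substrate -> catalyst + left-handed product; partner + catalyst + right-handed substrate -> catalyst + right-handed product
- the reaction counts as stopped when no species that holds the left-handed substrate and right-handed substrate together changes by six tenths of a point or more over the second half of the time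

1. at 10 min, what has stopped the reaction, if anything has (it is still moving / the partner has run out first / no working catalyst is left / all of the left-handed substrate has reacted)
2. part of the left-handed substrate and right-handed substrate together gone at 10 min
3. the left-handed product standing at 10 min, as a percentage of the left-handed substrate and right-handed substrate together charged
4. the right-handed substrate standing at 10 min, as a percentage of the left-handed substrate and right-handed substrate together charged
5. amount of left-handed product if the flask were left three thousand times as long, in percent of the left-handed substrate and right-handed substrate together charged

The earlier runs stood level from their first samples, within the scatter, so I looked for a reckoning without time. On the steps thought possible, partner decomposes and reacts at rates both proportional to [partner], so I divided one rate by the other. I called the result the waste ratio: the logarithm of charged over standing [left-handed substrate], per [catalyst] and per [decomposed reagent]. The north run averaged 12.3% left-handed and 46.4% right-handed substrate, so, if the level meant that its charge of 0.30 M of partner was used up, the partner not taken by substrate came to 0.0935 M, and I read a waste ratio of 8340 M⁻². The south run, at 19.9% and 48.1%, wasted 0.140 M and read 8240 M⁻².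

The flask has two extremes I could do in my head. With no partner wasted, conversion would be 60.0%; with every bit wasted, it would be nil. Its catalyst lies between those of south and north at the same partner charge, and south wasted more than north, so I took the mean of their waste, 0.117 M. The ratio then gave 15.5% left-handed substrate for the flask. With the mean right-handed loss of those runs, 2.7 percentage points, my conversion for the flask came to 37.2%.

The forecast named this end: the partner has run out first. It gave conversion 36.8% (35% to 38.6%), left-handed product 34.1% (32.6% to 35.6%), right-handed substrate 47.3% (46.5% to 48.1%) and left-handed product 34.1% (32.6% to 35.6%) on long standing, since “the product stays unchanged however long the flask stands”. My conversion stood slightly above its figure.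

The flask gave this end: the partner has run out first, with conversion 36.7%, left-handed product 34.0%, right-handed substrate 47.3%, and left-handed product 34.0% on long standing.

    partner → decomposed reagent (k = 0.0380 s⁻¹)
    partner + catalyst + left-handed substrate → catalyst + left-handed product (k = 310 M⁻² s⁻¹)
    partner + catalyst + right-handed substrate → catalyst + right-handed product (k = 15.0 M⁻² s⁻¹)

At 0.270 min partner in the flask went to left-handed product 1.6 times as fast as to decomposed reagent. Partner, the limiting reagent, stood at 0% of its charge by 10.0 min, and the waste ratio on 0.116 M of decomposed reagent gives 15.6% left-handed substrate, with 16.0% standing. With the other charges and the time held, the flask's right-handed substrate had moved by 5 points from its value at 0.633 M of partner. For the neighbour flask with 0.075 M of partner, the ratio, with the logarithm taken as linear in the partner balance and the right-handed loss set aside, gives 9.65% left-handed product; that flask gave 9.94%.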